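**Strategy.** The synthesis rests on disconnecting the C4–C5 bond of the butenolide (ring O1, C2 carbonyl, C3, C4, C5). Because C4 bears only hydrogen and C5 is an unsubstituted O–CH2 group, C5 is treated as a former methoxy carbon and C4 as a carbene carbon. The precursor is an α-keto dimethyl acetal; one-carbon homologation with lithiated trimethylsilyldiazomethane gives an alkylidene carbene that closes the ring by 1,5 C–H insertion into a methoxy group. The resulting 2-methoxy-2,5-dihydrofuran is a base-stable masked butenolide, joined by alkenyl–allyl coupling to a tetrahydrofuran–lactone made from (R)-linalool and oxidised to the lactone last.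

Key step: step 2

Assumptions: (R)-(−)-linalool of high enantiomeric purity and the L-fructose-derived enantiomer of the Shi ketone (prepared from L-sorbose) are taken as purchasable. Compounds drawn without a descriptor at the acetal carbon, the ozonide carbon or the carbinol carbon are mixtures of epimers at that centre, which is removed later in the route.

Step 1
Reactants: 1 1,1-dimethoxypropan-2-one; 2 1-bromobut-2-yne
Product: 4 1,1-dimethoxyhept-5-yn-2-one, via lithium enolate 3 (not isolated)
Conditions: LiN(iPr)2 (1.05 eq), THF, −78 °C; then 2 (0.8 eq), DMPU, −78 to −20 °C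
Reagents that add atoms: none
Why: kinetic deprotonation should occur at the methyl group (the acetal methine is hindered and its enolate would carry two donor oxygens), and the enolate is alkylated by the reactive propargylic bromide in an SN2 enolate alkylation, the excess of enolate limiting dialkylation.

Step 2
Reactants: 4 1,1-dimethoxyhept-5-yn-2-one; 5 (trimethylsilyl)diazomethane
Product: 9 2-methoxy-3-(pent-3-yn-1-yl)-2,5-dihydrofuran, via lithium alkoxide adduct 6 (not isolated), via diazoalkene 7 (not isolated), via alkylidene carbene 8 (not isolated)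
Conditions: 5, n-BuLi, THF, −78 °C; then 4, −78 to 0 °C; NaHCO3 work-up
Reagents that add atoms: none
Why: Lithiated 5 adds to the ketone of 4 to give 6, which loses lithium trimethylsilanolate in a Peterson-type elimination to diazoalkene 7; loss of N2 gives the free alkylidene carbene 8, whose vacant in-plane orbital inserts into a C–H bond of one methoxy group. The closest known reaction type is the 1,5 C–H insertion of alkylidene carbenes generated from α-alkoxy ketones by this Colvin-type homologation, which gives 2,5-dihydrofurans. The dihydrofuran ring closes by concerted 1,5-insertion through a five-membered transition state that joins the carbene carbon (future C4) to the methoxy carbon (future C5), the ether oxygen lone pair activating that C–H bond. The only new stereocentre is the acetal carbon C2, formed racemic because the two methoxy groups are enantiotopic; it is not controlled and is erased in step 11. The step needs chemoselectivity for the primary O–CH3 hydrogens, and the substrate secures it: the other 1,5-position, on the chain, is an sp carbon of the alkyne without hydrogen, the alkyne (unlike an alkene at that position) is a poor trap for the carbene, and six equivalent oxygen-activated hydrogens are on offer. The 1,2-shift to an alkyne should be slow for a carbene with two sp3 carbon substituents.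

Step 3
Reactants: 10 (3R)-3,7-dimethylocta-1,6-dien-3-ol
Product: 11 (2E,6R)-2,6-dimethylocta-2,7-diene-1,6-diol
Conditions: SeO2 (10 mol %), t-BuOOH (2 eq), salicylic acid (10 mol %), CH2Cl2, rt
Reagents that add atoms: tert-butyl hydroperoxide CC(C)(C)OO; selenium dioxide O=[Se]=O (catalytic oxygen carrier)
Why: SeO2 allylic oxidation (ene reaction, then [2,3]-sigmatropic shift) should hydroxylate the (E)-methyl group of the trisubstituted alkene selectively, the vinyl group having no allylic hydrogen and the carbinol stereocentre being untouched.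

Step 4
Reactants: 11 (2E,6R)-2,6-dimethylocta-2,7-diene-1,6-diol
Product: 12 (3R,6E)-8-bromo-3,7-dimethylocta-1,6-dien-3-ol
Conditions: CBr4, PPh3, 2,6-lutidine, CH2Cl2, −20 to 0 °C; used at once
Reagents that add atoms: carbon tetrabromide BrC(Br)(Br)Br
Why: Appel reaction, in which the primary allylic alcohol is displaced by SN2 attack of bromide on the alkoxyphosphonium ion without allylic transposition, while the hindered tertiary alcohol should not react at low temperature.

Step 5
Reactants: 12 (3R,6E)-8-bromo-3,7-dimethylocta-1,6-dien-3-ol; 13 ethyl acetate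
Product: 15 ethyl (4E,8R)-8-hydroxy-4,8-dimethyldeca-4,9-dienoate, via lithium enolate 14 (not isolated)
Conditions: 13, LiN(iPr)2 (3 eq), THF, −78 °C; CuI (20 mol %); then 12, −78 to −30 °C
Reagents that add atoms: none
Why: copper-assisted SN2 alkylation of the ester enolate at the primary allylic bromide adds the two missing chain carbons with retention of the (E)-alkene, the excess enolate deprotonating the tertiary hydroxyl, which is returned on work-up.

Step 6
Reactants: 15 ethyl (4E,8R)-8-hydroxy-4,8-dimethyldeca-4,9-dienoate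
Product: 16 ethyl 3-[(2S,3S)-3-[(3R)-3-hydroxy-3-methylpent-4-en-1-yl]-2-methyloxiran-2-yl]propanoate
Conditions: L-fructose-derived Shi ketone (30 mol %), KHSO5 (as the triple salt 2KHSO5·KHSO4·K2SO4), K2CO3, Bu4NHSO4, MeCN/dimethoxymethane/aqueous Na2B4O7 buffer, 0 °C
Reagents that add atoms: potassium peroxymonosulfate [K+].[O-]S(=O)(=O)OO
Why: Shi asymmetric epoxidation, in which the chiral dioxirane attacks only the electron-rich trisubstituted alkene through a spiro transition state, and the catalyst (this enantiomer gives (S,S)-epoxides from (E)-trisubstituted alkenes) sets both oxirane stereocentres independently of the remote carbinol centre.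

Step 7
Reactants: 16 ethyl 3-[(2S,3S)-3-[(3R)-3-hydroxy-3-methylpent-4-en-1-yl]-2-methyloxiran-2-yl]propanoate
Product: 18 (5S)-5-[(2R,5R)-5-ethenyl-5-methyloxolan-2-yl]-5-methyloxolan-2-one, via hydroxy ester 17 (not isolated)
Conditions: camphorsulfonic acid (10 mol %), CH2Cl2, 0 °C to rt, then 40 °C
Reagents that add atoms: none
Why: acid-catalysed 5-exo-tet epoxy-alcohol cyclisation, in which the tertiary hydroxyl opens the epoxide at its secondary carbon with inversion (setting the ring CH centre as R and the 2,5-trans tetrahydrofuran), while the epoxide oxygen stays on the quaternary carbon with retention (S) and then lactonises onto the ethyl ester.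

Step 8
Reactants: 18 (5S)-5-[(2R,5R)-5-ethenyl-5-methyloxolan-2-yl]-5-methyloxolan-2-one
Product: 20 (2R,5R)-2-methyl-5-[(2S)-2-methyl-5-oxooxolan-2-yl]oxolane-2-carbaldehyde, via ozonide 19 (not isolated)
Conditions: O3, CH2Cl2, −78 °C; then PPh3, −78 °C to rt
Reagents that add atoms: ozone [O-][O+]=O
Why: ozonolysis with reductive work-up cleaves the only alkene, and the aldehyde produced sits on a quaternary carbon and cannot epimerise.

Step 9
Reactants: 20 (2R,5R)-2-methyl-5-[(2S)-2-methyl-5-oxooxolan-2-yl]oxolane-2-carbaldehyde; 21 vinylmagnesium bromide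
Product: 23 methyl 1-[(2R,5R)-2-methyl-5-[(2S)-2-methyl-5-oxooxolan-2-yl]oxolan-2-yl]prop-2-en-1-yl carbonate, via magnesium alkoxide 22 (not isolated)
Conditions: CH2=CHMgBr (1.1 eq), THF, −78 °C; then ClCO2Me, −78 to 0 °C
Reagents that add atoms: methyl chloroformate COC(=O)Cl
Why: Grignard 1,2-addition to the aldehyde (far more electrophilic than the lactone at −78 °C) followed by O-acylation of the alkoxide, the new carbinol centre being formed as a mixture that does not matter because it becomes an sp2 carbon in step 10.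

Step 10
Reactants: 9 2-methoxy-3-(pent-3-yn-1-yl)-2,5-dihydrofuran; 23 methyl 1-[(2R,5R)-2-methyl-5-[(2S)-2-methyl-5-oxooxolan-2-yl]oxolan-2-yl]prop-2-en-1-yl carbonate
Product: 26 (5S)-5-[(2R,5R)-5-[(1E,4E)-7-(2-methoxy-2,5-dihydrofuran-3-yl)-4-methylhepta-1,4-dien-1-yl]-5-methyloxolan-2-yl]-5-methyloxolan-2-one, via alkenylzirconocene 24 (not isolated), via alkenylzinc chloride 25 (not isolated)
Conditions: 9 (1.5 eq), Cp2Zr(H)Cl (1.7 eq), THF, rt to 40 °C; ZnCl2 (1.5 eq), 0 °C; then 23 (1 eq), Pd(PPh3)4 (5 mol %), THF, rt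
Reagents that add atoms: none
Why: syn-hydrozirconation of the methyl alkyne should, after equilibration with a slight excess of reagent, place zirconium on the less hindered methyl-bearing carbon and fix the (E)-trisubstituted geometry, and transmetalation to zinc followed by Negishi-type alkenyl–allyl coupling through a syn π-allylpalladium intermediate joins the alkenyl group to the unhindered CH2 terminus (the other terminus is next to a quaternary carbon) with retention, giving the (E)-disubstituted alkene.

Step 11
Reactants: 26 (5S)-5-[(2R,5R)-5-[(1E,4E)-7-(2-methoxy-2,5-dihydrofuran-3-yl)-4-methylhepta-1,4-dien-1-yl]-5-methyloxolan-2-yl]-5-methyloxolan-2-one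
Product: 28 (5S)-5-methyl-5-[(2R,5R)-5-methyl-5-[(1E,4E)-4-methyl-7-(2-oxo-2,5-dihydrofuran-3-yl)hepta-1,4-dien-1-yl]oxolan-2-yl]oxolan-2-one, via lactol 27 (not isolated)
Conditions: CrO3, H2SO4, H2O, acetone, −10 to 0 °C, short reaction time
Reagents that add atoms: water O
Why: Jones oxidation of a lactol methyl ether, in which aqueous acid exchanges methoxy for hydroxyl and the allylic lactol 27 should be oxidised rapidly by hexavalent chromium to the butenolide, both acetal epimers converging and no stereocentre being touched.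

**Compound list**

1 | 1,1-dimethoxypropan-2-one | CC(=O)C(OC)OC | starting material
2 | 1-bromobut-2-yne | CC#CCBr | starting material
3 | lithium 3,3-dimethoxyprop-1-en-2-olate | C=C(O[Li])C(OC)OC | intermediate
4 | 1,1-dimethoxyhept-5-yn-2-one | CC#CCCC(=O)C(OC)OC | intermediate
5 | (trimethylsilyl)diazomethane | C[Si](C)(C)C=[N+]=[N-] | starting material
6 | lithium 1-diazo-2-(dimethoxymethyl)-1-(trimethylsilyl)hept-5-yn-2-olate | CC#CCCC(O[Li])(C(OC)OC)C(=[N+]=[N-])[Si](C)(C)C | intermediate
7 | 1-diazo-2-(dimethoxymethyl)hept-1-en-5-yne | CC#CCCC(=C=[N+]=[N-])C(OC)OC | intermediate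
8 | 2-(dimethoxymethyl)hept-1-en-5-yn-1-ylidene (free alkylidene carbene) | CC#CCCC(=[C])C(OC)OC | intermediate
9 | 2-methoxy-3-(pent-3-yn-1-yl)-2,5-dihydrofuran (racemic at the acetal carbon) | CC#CCCC1=CCOC1OC | intermediate
10 | (3R)-3,7-dimethylocta-1,6-dien-3-ol, (R)-linalool | C=C[C@](C)(O)CCC=C(C)C | starting material
11 | (2E,6R)-2,6-dimethylocta-2,7-diene-1,6-diol | C=C[C@](C)(O)CC/C=C(\C)CO | intermediate
12 | (3R,6E)-8-bromo-3,7-dimethylocta-1,6-dien-3-ol | C=C[C@](C)(O)CC/C=C(\C)CBr | intermediate
13 | ethyl acetate | CCOC(C)=O | starting material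
14 | lithium 1-ethoxyethen-1-olate | C=C(O[Li])OCC | intermediate
15 | ethyl (4E,8R)-8-hydroxy-4,8-dimethyldeca-4,9-dienoate | C=C[C@](C)(O)CC/C=C(\C)CCC(=O)OCC | intermediate
16 | ethyl 3-[(2S,3S)-3-[(3R)-3-hydroxy-3-methylpent-4-en-1-yl]-2-methyloxiran-2-yl]propanoate | C=C[C@](C)(O)CC[C@@H]1O[C@@]1(C)CCC(=O)OCC | intermediate
17 | ethyl (4S)-4-[(2R,5R)-5-ethenyl-5-methyloxolan-2-yl]-4-hydroxypentanoate | C=C[C@@]1(C)CC[C@H]([C@@](C)(O)CCC(=O)OCC)O1 | intermediate
18 | (5S)-5-[(2R,5R)-5-ethenyl-5-methyloxolan-2-yl]-5-methyloxolan-2-one | C=C[C@@]1(C)CC[C@H]([C@]2(C)CCC(=O)O2)O1 | intermediate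
19 | (5S)-5-methyl-5-[(2R,5R)-5-methyl-5-(1,2,4-trioxolan-3-yl)oxolan-2-yl]oxolan-2-one (ozonide, both epimers) | C1(OCOO1)[C@@]2(C)CC[C@H]([C@]3(C)CCC(=O)O3)O2 | intermediate
20 | (2R,5R)-2-methyl-5-[(2S)-2-methyl-5-oxooxolan-2-yl]oxolane-2-carbaldehyde | O=C[C@@]1(C)CC[C@H]([C@]2(C)CCC(=O)O2)O1 | intermediate
21 | vinylmagnesium bromide | C=C[Mg]Br | starting material
22 | bromomagnesium 1-[(2R,5R)-2-methyl-5-[(2S)-2-methyl-5-oxooxolan-2-yl]oxolan-2-yl]prop-2-en-1-olate (both epimers) | C=CC(O[Mg]Br)[C@@]1(C)CC[C@H]([C@]2(C)CCC(=O)O2)O1 | intermediate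
23 | methyl 1-[(2R,5R)-2-methyl-5-[(2S)-2-methyl-5-oxooxolan-2-yl]oxolan-2-yl]prop-2-en-1-yl carbonate (both epimers) | C=CC(OC(=O)OC)[C@@]1(C)CC[C@H]([C@]2(C)CCC(=O)O2)O1 | intermediate
24 | chlorobis(cyclopentadienyl)[(2E)-5-(2-methoxy-2,5-dihydrofuran-3-yl)pent-2-en-2-yl]zirconium (cyclopentadienyl rings drawn sigma-bonded) | C/C(=C\CCC1=CCOC1OC)[Zr](Cl)(C1C=CC=C1)C1C=CC=C1 | intermediate
25 | chloro[(2E)-5-(2-methoxy-2,5-dihydrofuran-3-yl)pent-2-en-2-yl]zinc | C/C(=C\CCC1=CCOC1OC)[Zn]Cl | intermediate
26 | (5S)-5-[(2R,5R)-5-[(1E,4E)-7-(2-methoxy-2,5-dihydrofuran-3-yl)-4-methylhepta-1,4-dien-1-yl]-5-methyloxolan-2-yl]-5-methyloxolan-2-one (both acetal epimers) | C/C(=C\CCC1=CCOC1OC)C/C=C/[C@@]1(C)CC[C@H]([C@]2(C)CCC(=O)O2)O1 | intermediate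
27 | (5S)-5-[(2R,5R)-5-[(1E,4E)-7-(2-hydroxy-2,5-dihydrofuran-3-yl)-4-methylhepta-1,4-dien-1-yl]-5-methyloxolan-2-yl]-5-methyloxolan-2-one (lactol, both epimers) | C/C(=C\CCC1=CCOC1O)C/C=C/[C@@]1(C)CC[C@H]([C@]2(C)CCC(=O)O2)O1 | intermediate
28 | (5S)-5-methyl-5-[(2R,5R)-5-methyl-5-[(1E,4E)-4-methyl-7-(2-oxo-2,5-dihydrofuran-3-yl)hepta-1,4-dien-1-yl]oxolan-2-yl]oxolan-2-one | C/C(=C\CCC1=CCOC1=O)C/C=C/[C@@]1(C)CC[C@H]([C@]2(C)CCC(=O)O2)O1 | target

**Step count.** Total: 11 steps. Longest linear sequence: 9 steps (steps 3 to 11, from (R)-linalool); the dihydrofuran branch contributes steps 1 and 2.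

**Steps most likely to fail**

Step 2. The lithiated diazomethane may act as a base and enolise ketone 4 instead of adding, and insertion of carbene 8 into a primary C–H bond may be slow enough for the 1,2-shift to compete. Fallback, setting out from 4 and returning at 9: Wittig bromomethylenation of 4 with the ylide from (bromomethyl)triphenylphosphonium bromide and KOtBu (THF, −78 °C to rt) would give 1-bromo-2-(dimethoxymethyl)hept-1-en-5-yne F1 as an E/Z mixture, both isomers being usable. α-Elimination with KN(SiMe3)2 in Et2O at rt would then generate the same alkylidene carbene 8 without a nucleophilic addition to the ketone and without diazo intermediates, and 8 closes to 9 as before.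

Step 10. Hydrozirconation of the methyl alkyne may give incomplete regiocontrol, ionisation of the hindered branched carbonate may be slow, and the Lewis-acidic zinc salt may strip methanol from the acetal. Fallback, setting out from enolate 3 and from aldehyde 20 and returning at 26: the cross-coupling is moved to the bond between the doubly allylic CH2 and the disubstituted alkene, so that both partners are regiodefined.
- Enolate 3 would be alkylated with ethyl (E)-4-bromo-2-methylbut-2-enoate (CCOC(=O)/C(C)=C/CBr) to ethyl (2E)-7,7-dimethoxy-2-methyl-6-oxohept-2-enoate F2.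
- The conditions of step 2 would convert F2 into ethyl (2E)-5-(2-methoxy-2,5-dihydrofuran-3-yl)-2-methylpent-2-enoate F3; the electron-poor enoate is not expected to trap the electrophilic carbene.
- iBu2AlH (CH2Cl2, −78 °C) would give (2E)-5-(2-methoxy-2,5-dihydrofuran-3-yl)-2-methylpent-2-en-1-ol F4, and CBr4/PPh3 the allylic bromide 3-[(3E)-5-bromo-4-methylpent-3-en-1-yl]-2-methoxy-2,5-dihydrofuran F5.
- Aldehyde 20 would be homologated with dimethyl (1-diazo-2-oxopropyl)phosphonate and K2CO3 in MeOH (Ohira–Bestmann reaction) to (5S)-5-[(2R,5R)-5-ethynyl-5-methyloxolan-2-yl]-5-methyloxolan-2-one F6.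
- Hydrostannylation of F6 (Bu3SnH, PdCl2(PPh3)2 cat., THF) would give the (E)-alkenylstannane (5S)-5-methyl-5-[(2R,5R)-5-methyl-5-[(E)-2-(tributylstannyl)ethenyl]oxolan-2-yl]oxolan-2-one F7.
- Stille coupling of F5 with F7 (Pd2(dba)3, AsPh3, DMF, rt) would give 26.

Step 11. Under the strongly acidic conditions the oxocarbenium ion may lose a proton and aromatise to a 3-alkylfuran before water traps it, and the tertiary allylic ether may ionise. Fallback, setting out from 26 and returning at 28: hydrolysis and oxidation are separated. Buffered hydrolysis (pyridinium p-toluenesulfonate, acetone/H2O, rt) would give lactol 27, now isolated, and Fetizon oxidation (Ag2CO3 on Celite, toluene, reflux) would oxidise the allylic lactol to 28 under neutral, chromium-free conditions.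

**Further compounds**

F1 | step 2 | 1-bromo-2-(dimethoxymethyl)hept-1-en-5-yne (E/Z mixture) | CC#CCCC(=CBr)C(OC)OC
F2 | step 10 | ethyl (2E)-7,7-dimethoxy-2-methyl-6-oxohept-2-enoate | CCOC(=O)/C(C)=C/CCC(=O)C(OC)OC
F3 | step 10 | ethyl (2E)-5-(2-methoxy-2,5-dihydrofuran-3-yl)-2-methylpent-2-enoate | CCOC(=O)/C(C)=C/CCC1=CCOC1OC
F4 | step 10 | (2E)-5-(2-methoxy-2,5-dihydrofuran-3-yl)-2-methylpent-2-en-1-ol | OC/C(C)=C/CCC1=CCOC1OC
F5 | step 10 | 3-[(3E)-5-bromo-4-methylpent-3-en-1-yl]-2-methoxy-2,5-dihydrofuran | BrC/C(C)=C/CCC1=CCOC1OC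
F6 | step 10 | (5S)-5-[(2R,5R)-5-ethynyl-5-methyloxolan-2-yl]-5-methyloxolan-2-one | C#C[C@@]1(C)CC[C@H]([C@]2(C)CCC(=O)O2)O1
F7 | step 10 | (5S)-5-methyl-5-[(2R,5R)-5-methyl-5-[(E)-2-(tributylstannyl)ethenyl]oxolan-2-yl]oxolan-2-one | CCCC[Sn](CCCC)(CCCC)/C=C/[C@@]1(C)CC[C@H]([C@]2(C)CCC(=O)O2)O1
F0 | step 11 | none | none
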